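## Retrosynthetic overview
1. Target ⇒ (2 e⁻ reduction) its 5,8-quinone ⇒ break the aryl C8a–O1 bond. The pyranone is closed by attack of a chain carbinol oxygen on C-3 of a 2-(β-hydroxyacyl)-1,4-benzoquinone, mirroring the hydroquinone/quinone shuttle presumed in the biogenesis. The stereocentre is only a spectator.
2. Acylquinone ⇒ acylhydroquinone (dehydrogenation in the same flask).
3. β-Hydroxy ketone ⇒ catalytic enantioselective Mukaiyama aldol, which sets the future C-2. The partners are the per-silylated enol form of 2',5'-dihydroxyacetophenone (1) and (13Z)-octadec-13-enal (2), which brings in the whole Z-olefinic chain.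
4. Ring order: the benzene ring is bought. The dihydropyranone is the only ring formed, and it is formed last.

Assumption: 2 is bought as the commercial moth-pheromone component (high Z purity), and N-tosyl-D-tryptophan and n-BuB(OH)2 for the catalyst are also bought, so catalyst make-up is not counted as a step.

## Route

Step 1
Reactants: 1 2',5'-dihydroxyacetophenone
Product: 3 1-[2,5-bis(trimethylsilyloxy)phenyl]-1-(trimethylsilyloxy)ethene
Conditions: TMSOTf (3.6 equiv), Et3N (5 equiv), CH2Cl2, 0 °C to rt, 2 h; pentane extraction, Kugelrohr distillation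
Reagents that add atoms: trimethylsilyl trifluoromethanesulfonate (TMSOTf), C[Si](C)(C)OS(=O)(=O)C(F)(F)F
Why: Soft enolisation/silylation, in which TMSOTf activates the ketone, Et3N removes the only enolisable proton type and both phenols are O-silylated, so one operation masks the hydroquinone and makes the Mukaiyama nucleophile (no stereocentre).

Step 2
Reactants: 3 1-[2,5-bis(trimethylsilyloxy)phenyl]-1-(trimethylsilyloxy)ethene; 2 (13Z)-octadec-13-enal
Product: 5 (3R,15Z)-1-(2,5-dihydroxyphenyl)-3-hydroxyicos-15-en-1-one, via tris-TMS aldol adduct 4 (not isolated)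
Conditions: (R)-2-butyl-4-(indol-3-ylmethyl)-3-tosyl-1,3,2-oxazaborolidin-5-one (20 mol %, pre-formed from N-Ts-D-Trp and n-BuB(OH)2), EtCN–CH2Cl2 3:1, −78 °C, 14 h; then 1 M HCl, THF, 0 °C, 30 min; recrystallise (hexane–EtOAc, −20 °C) to raise the ee; check by chiral HPLC and Mosher ester
Reagents that add atoms: none
Why: Catalytic enantioselective Mukaiyama aldol with a tryptophan-derived oxazaborolidinone, in which the boron-bound aldehyde is held by a formyl C–H···O contact with one face stacked on the indole; the (S)-catalyst exposes the Re face, so the (R)-catalyst sends the enol silane to the Si face of 2 and sets C-3 as R (about 85–90 % ee is typical for unbranched aldehydes with aryl methyl ketone enol silanes), and the acid work-up strips all three TMS groups.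

Step 3
Reactants: 5 (3R,15Z)-1-(2,5-dihydroxyphenyl)-3-hydroxyicos-15-en-1-one
Product: 8 (2R)-2-[(12Z)-heptadec-12-en-1-yl]-5,8-dihydroxy-2,3-dihydro-4H-chromen-4-one, via acylquinone 6 (not isolated), via chromanetrione 7 (not isolated)
Conditions: Ag2O (6 equiv), MgSO4, CH2Cl2 (5 mM), rt, dark, 1–2 h; filter (Celite); shake the filtrate at once with sat. aq Na2S2O4, N2, 5 min; chromatography on silica with 0.5 % AcOH in the eluent
Reagents that add atoms: none
Why: Proposed new method: Ag2O dehydrogenates the acylhydroquinone to the 2-acyl-1,4-benzoquinone 6, whose C-3 is the β-carbon of both the ring enone and the exocyclic ketone and is the site where amines, thiols, enol ethers and HCl are known to add, so the tethered (R)-carbinol oxygen closes the pyranone by 6-endo-trig oxa-Michael addition and enolisation without touching the stereocentre (retention, because the new bond is O–C8a and not O–C2); the electron-richer cyclised hydroquinone is re-oxidised by 6 or Ag2O, so the mixture is deliberately driven to the single quinone 7 and dithionite returns it to 8, the closest known reaction type being the one-pot Ag2O oxidation, C-3 heteronucleophile addition and re-oxidation of acylhydroquinones.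

## Compound list
1 | 2',5'-dihydroxyacetophenone | CC(=O)c1cc(O)ccc1O | starting material
2 | (13Z)-octadec-13-enal | CCCC/C=C\CCCCCCCCCCCC=O | starting material
3 | 1-[2,5-bis(trimethylsilyloxy)phenyl]-1-(trimethylsilyloxy)ethene | C=C(O[Si](C)(C)C)c1cc(O[Si](C)(C)C)ccc1O[Si](C)(C)C | intermediate
4 | (3R,15Z)-1-[2,5-bis(trimethylsilyloxy)phenyl]-3-(trimethylsilyloxy)icos-15-en-1-one | CCCC/C=C\CCCCCCCCCCC[C@@H](O[Si](C)(C)C)CC(=O)c1cc(O[Si](C)(C)C)ccc1O[Si](C)(C)C | intermediate
5 | (3R,15Z)-1-(2,5-dihydroxyphenyl)-3-hydroxyicos-15-en-1-one | CCCC/C=C\CCCCCCCCCCC[C@@H](O)CC(=O)c1cc(O)ccc1O | intermediate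
6 | 2-[(3R,15Z)-3-hydroxyicos-15-enoyl]cyclohexa-2,5-diene-1,4-dione | CCCC/C=C\CCCCCCCCCCC[C@@H](O)CC(=O)C1=CC(=O)C=CC1=O | intermediate
7 | (2R)-2-[(12Z)-heptadec-12-en-1-yl]-2,3-dihydro-4H-chromene-4,5,8-trione | CCCC/C=C\CCCCCCCCCCC[C@@H]1CC(=O)C2=C(O1)C(=O)C=CC2=O | intermediate
8 | (2R)-2-[(12Z)-heptadec-12-en-1-yl]-5,8-dihydroxy-2,3-dihydro-4H-chromen-4-one | CCCC/C=C\CCCCCCCCCCC[C@@H]1CC(=O)c2c(O)ccc(O)c2O1 | target

## Step count and risks
Total step count: 3. Longest linear sequence: 3.

**Most likely to fail: step 3.** The carbinol may not add to the quinone C–H carbon. Quinone/hydroquinone cross-redox or dehydration of 6 may win. Compound 7 may also open by E1cB or tautomerise to the chromone.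

The fallback sets out from 5 and comes back at 7. It changes the C–O bond formation from conjugate addition to addition–elimination.
- 5 is oxidised briefly with Ag2O and filtered. The solution of 6 is then treated with dry HCl in Et2O at 0 °C.
- Chloride adds at C-3 to give (3R,15Z)-1-(2-chloro-3,6-dihydroxyphenyl)-3-hydroxyicos-15-en-1-one F1.
- Fresh Ag2O in CH2Cl2 re-oxidises it to 2-chloro-3-[(3R,15Z)-3-hydroxyicos-15-enoyl]cyclohexa-2,5-diene-1,4-dione F2, a vinylogous acid chloride.
- The tethered alcohol displaces chloride, which silver scavenges. This gives 7 directly with no hydroquinone intermediate, and therefore no cross-redox.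
- The dithionite wash of step 3 then gives 8.

**Second: step 2.** The ortho-silyloxy enol silane may give insufficient ee. The C18 aldehyde may be poorly soluble at −78 °C. A silyl-cation-catalysed racemic background reaction is also possible.

The fallback sets out from 2 and comes back at 6. It takes the stereocentre from a kinetic resolution and uses acyl-anion chemistry instead of an aldol.
- Dimethylsulfonium methylide (Me3SI, NaH, DMSO–THF, 0 °C) converts 2 into racemic 2-[(12Z)-heptadec-12-en-1-yl]oxirane F3.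
- Hydrolytic kinetic resolution with (R,R)-(salen)Co(III)OAc (0.5 mol %) and 0.55 equiv H2O leaves (2R)-2-[(12Z)-heptadec-12-en-1-yl]oxirane F4 in >99 % ee.
- 2-(2,5-Dimethoxyphenyl)-1,3-dithiane F5 is made from 2,5-dimethoxybenzaldehyde and propane-1,3-dithiol with BF3·OEt2.
- F5 is lithiated (n-BuLi, THF, −30 °C) and opens F4 at the CH2 terminus to give (2R,14Z)-1-[2-(2,5-dimethoxyphenyl)-1,3-dithian-2-yl]nonadec-14-en-2-ol F6.
- MeI/CaCO3 in aqueous MeCN unmasks the ketone to (3R,15Z)-1-(2,5-dimethoxyphenyl)-3-hydroxyicos-15-en-1-one F7.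
- CAN (2.5 equiv, MeCN–H2O, 0 °C) oxidatively demethylates F7 to 6. This is extracted into CH2Cl2, dried and carried on under the step 3 conditions.

**Third: step 1.** The aryl TMS ethers are hydrolytically fragile, and tris-silylation may be incomplete.

The fallback sets out from 1 and comes back at 6. It masks the hydroquinone as methyl ethers, which are later removed oxidatively rather than hydrolytically.
- MeI/K2CO3 in acetone turns 1 into 2',5'-dimethoxyacetophenone F8.
- TMSOTf/Et3N gives the robust, distillable 1-(2,5-dimethoxyphenyl)-1-(trimethylsilyloxy)ethene F9.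
- The same oxazaborolidinone-catalysed aldol with 2 gives (3R,15Z)-1-(2,5-dimethoxyphenyl)-3-(trimethylsilyloxy)icos-15-en-1-one F10.
- Acid work-up gives the dimethoxy aldol F7 described above.
- CAN oxidation of F7 delivers 6 for the ring closure of step 3.

## Further compounds
F1 | step 3 | (3R,15Z)-1-(2-chloro-3,6-dihydroxyphenyl)-3-hydroxyicos-15-en-1-one | CCCC/C=C\CCCCCCCCCCC[C@@H](O)CC(=O)c1c(Cl)c(O)ccc1O
F2 | step 3 | 2-chloro-3-[(3R,15Z)-3-hydroxyicos-15-enoyl]cyclohexa-2,5-diene-1,4-dione | CCCC/C=C\CCCCCCCCCCC[C@@H](O)CC(=O)C1=C(Cl)C(=O)C=CC1=O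
F3 | step 2 | racemic 2-[(12Z)-heptadec-12-en-1-yl]oxirane | CCCC/C=C\CCCCCCCCCCCC1CO1
F4 | step 2 | (2R)-2-[(12Z)-heptadec-12-en-1-yl]oxirane | CCCC/C=C\CCCCCCCCCCC[C@@H]1CO1
F5 | step 2 | 2-(2,5-dimethoxyphenyl)-1,3-dithiane | COc1ccc(OC)c(c1)C1SCCCS1
F6 | step 2 | (2R,14Z)-1-[2-(2,5-dimethoxyphenyl)-1,3-dithian-2-yl]nonadec-14-en-2-ol | CCCC/C=C\CCCCCCCCCCC[C@@H](O)CC1(SCCCS1)c1cc(OC)ccc1OC
F7 | step 2 | (3R,15Z)-1-(2,5-dimethoxyphenyl)-3-hydroxyicos-15-en-1-one | CCCC/C=C\CCCCCCCCCCC[C@@H](O)CC(=O)c1cc(OC)ccc1OC
F8 | step 1 | 2',5'-dimethoxyacetophenone | CC(=O)c1cc(OC)ccc1OC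
F9 | step 1 | 1-(2,5-dimethoxyphenyl)-1-(trimethylsilyloxy)ethene | C=C(O[Si](C)(C)C)c1cc(OC)ccc1OC
F10 | step 1 | (3R,15Z)-1-(2,5-dimethoxyphenyl)-3-(trimethylsilyloxy)icos-15-en-1-one | CCCC/C=C\CCCCCCCCCCC[C@@H](O[Si](C)(C)C)CC(=O)c1cc(OC)ccc1OC
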